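The retrosynthesis first removes the four aryl benzyl ethers. It then cuts C8–C8a and C4a–C5, which takes C5–C8 of ring A away as methyl acetoacetate, then C2–C3 and O1–C8a of ring C, and last the biaryl bond C3'–C6''.
The feature that allows this: with ring A trimmed to its C4a=C8a edge, ring C (O1, C2, C3, C4, C4a, C8a) is a 2-aryl-2,3-dihydro-4H-pyran-4-one. C2 and O1 are then the carbonyl atoms of a ring B aldehyde, and C3, C4, C4a, C8a are the four carbons of a 1-methoxy-3-silyloxybutadiene.
In the forward direction, the flavone half (from apigenin) is joined to ring B, ring C is closed on the aldehyde, C4a receives a sulfinyl group, ring A is annulated onto C4a=C8a, and hydrogenolysis ends the route.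
C2 is the only stereocentre. (S)-BINOL on titanium sets it when ring C closes, and it is kept because no later step contains a base that enolises C3, the one event that lets O1 leave C2.

Key step: step 7

Locants: the flavanone half is O1–C8a (rings A and C) and C1'–C6' (ring B); the flavone half is double-primed and its 4-oxygenated phenyl ring triple-primed. Ar = 4-(benzyloxy)-3-{5,7-bis(benzyloxy)-2-[4-(benzyloxy)phenyl]-4-oxo-4H-chromen-6-yl}phenyl.
Assumption on the catalyst sense: (S)-BINOL on titanium is taken to open the Si face of an aromatic aldehyde to carbon nucleophiles, as in the related allyl and enol silane additions. A trial with 4-(benzyloxy)benzaldehyde should confirm this before the biaryl aldehyde is committed; otherwise only the ligand antipode changes.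
Assumption on the axis: the C3'–C6'' axis carries three ortho oxygen substituents and one ortho hydrogen and has no descriptor in the target, so it is treated as freely rotating. Benzylated intermediates may appear as slowly exchanging rotamers, which has no bearing on C2.

Step 1
Reactants: 1 apigenin
Product: 2 7-(benzyloxy)-2-[4-(benzyloxy)phenyl]-5-hydroxy-4H-chromen-4-one
Conditions: BnBr (2.1 equiv), K2CO3, DMF, rt
Reagents that add atoms: benzyl bromide, BrCc1ccccc1
Why: Williamson etherification takes the acidic, unhindered 7- and 4'-phenols, while the 5-OH is held in a hydrogen bond to the C4 carbonyl and should stay free at this stoichiometry.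

Step 2
Reactants: 2 7-(benzyloxy)-2-[4-(benzyloxy)phenyl]-5-hydroxy-4H-chromen-4-one
Product: 3 7-(benzyloxy)-2-[4-(benzyloxy)phenyl]-5-hydroxy-6-iodo-4H-chromen-4-one
Conditions: BnMe3N·ICl2, CaCO3, CH2Cl2/MeOH, rt
Reagents that add atoms: benzyltrimethylammonium dichloroiodate, C[N+](C)(C)Cc1ccccc1.Cl[I-]Cl
Why: In this electrophilic aromatic iodination, flavones with a free 5-OH and a blocked O7 are known to react with the dichloroiodate ortho to the phenol at C6 rather than at C8, and CaCO3 takes up the HCl.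

Step 3
Reactants: 3 7-(benzyloxy)-2-[4-(benzyloxy)phenyl]-5-hydroxy-6-iodo-4H-chromen-4-one
Product: 4 5,7-bis(benzyloxy)-2-[4-(benzyloxy)phenyl]-6-iodo-4H-chromen-4-one
Conditions: BnBr (excess), K2CO3, DMF, 70 °C
Reagents that add atoms: benzyl bromide, BrCc1ccccc1
Why: Williamson etherification with excess halide and heat breaks the chelate of the 5-OH, which must be capped because a free peri phenol would bind titanium in step 7.

Step 4
Reactants: 5 3-bromo-4-hydroxybenzaldehyde
Product: 6 4-(benzyloxy)-3-bromobenzaldehyde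
Conditions: BnBr, K2CO3, DMF, rt
Reagents that add atoms: benzyl bromide, BrCc1ccccc1
Why: This is a Williamson etherification of an acidic para-formyl phenol with no competing site.

Step 5
Reactants: 6 4-(benzyloxy)-3-bromobenzaldehyde
Product: 7 4-(benzyloxy)-3-(4,4,5,5-tetramethyl-1,3,2-dioxaborolan-2-yl)benzaldehyde
Conditions: B2pin2, PdCl2(dppf) (cat.), KOAc, 1,4-dioxane, 85 °C
Reagents that add atoms: bis(pinacolato)diboron, CC1(C)OB(OC1(C)C)B1OC(C)(C)C(C)(C)O1
Why: Miyaura borylation tolerates the aldehyde, and boron is placed on the less hindered partner instead of the doubly ortho-substituted flavone C6.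

Step 6
Reactants: 4 5,7-bis(benzyloxy)-2-[4-(benzyloxy)phenyl]-6-iodo-4H-chromen-4-one; 7 4-(benzyloxy)-3-(4,4,5,5-tetramethyl-1,3,2-dioxaborolan-2-yl)benzaldehyde
Product: 8 4-(benzyloxy)-3-{5,7-bis(benzyloxy)-2-[4-(benzyloxy)phenyl]-4-oxo-4H-chromen-6-yl}benzaldehyde (Ar-CHO)
Conditions: Pd(OAc)2 (cat.), SPhos, K3PO4, toluene/H2O, 90 °C
Reagents that add atoms: none
Why: In this Suzuki-Miyaura coupling, 6-iodo-5,7-dialkoxyflavones are established electrophiles for C6''–aryl bonds, the iodide adds readily to zerovalent palladium, the bulky biarylphosphine copes with three ortho substituents, and K3PO4 leaves the non-enolisable aldehyde alone.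

Step 7
Reactants: 8 4-(benzyloxy)-3-{5,7-bis(benzyloxy)-2-[4-(benzyloxy)phenyl]-4-oxo-4H-chromen-6-yl}benzaldehyde; 9 (E)-1-methoxy-3-(trimethylsilyloxy)buta-1,3-diene
Product: 11 (2S)-2-Ar-2,3-dihydro-4H-pyran-4-one, via silylated aldol adduct 10 (not isolated)
Conditions: Ti(OiPr)4 (20 mol %), (S)-BINOL (40 mol %), 4 Å MS, CH2Cl2, −20 °C; then CF3CO2H, CH2Cl2, 0 °C, short contact
Reagents that add atoms: none
Why: The formyl oxygen of 8 coordinates to the BINOL complex of tetravalent titanium, the unsubstituted terminus of 9 adds to the carbonyl carbon in a Mukaiyama aldol step (bond C2–C3), and silyl transfer gives 10. Trifluoroacetic acid then frees the C2 oxygen, which closes ring C by a 6-endo-trig oxa-Michael addition to the methoxy-bearing enone carbon (bond O1–C8a) followed by loss of methanol, so the outcome is that of a [4+2] hetero-Diels-Alder reaction. The closest known reaction type is the titanium-BINOL catalysed addition of this diene to aromatic aldehydes, 4-alkoxybenzaldehydes included. C2 is the only new stereocentre and is controlled by the ligand alone: (S)-BINOL covers the Re face, the diene arrives on the Si face and the (S) configuration results, the formyl group lying meta to the biaryl axis and outside its steric reach. The step needs the aldehyde to react in the presence of the flavone: the pyrone carbonyl is at least as good a donor to titanium as the aldehyde, but its binding is reversible, hindered by the peri 5''-O-benzyl group and unproductive because the 2''-aryl pyrone is no partner for the diene, which is why a raised catalyst loading is chosen. Full benzylation removes every phenol that could displace BINOL from titanium.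

Step 8
Reactants: 11 (2S)-2-Ar-2,3-dihydro-4H-pyran-4-one
Product: 13 (2S)-2-Ar-5-(phenylsulfanyl)-2,3-dihydro-4H-pyran-4-one, via chloro sulfide adduct 12 (not isolated)
Conditions: PhSH, NCS, CH2Cl2, 0 °C; add 11, −78 °C; then Et3N, −78 to 0 °C
Reagents that add atoms: thiophenol, Sc1ccccc1 (transferred as benzenesulfenyl chloride, ClSc1ccccc1)
Why: This is the known addition-elimination α-sulfenylation of enones and enol ethers, in which sulfur goes to the nucleophilic enol ether carbon C4a, chloride goes to C8a and Et3N removes HCl, while at −78 °C the carbonyl-deactivated benzyloxyarenes should not compete and Et3N is too weak to enolise C3.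

Step 9
Reactants: 13 (2S)-2-Ar-5-(phenylsulfanyl)-2,3-dihydro-4H-pyran-4-one
Product: 14 (2S)-2-Ar-5-(phenylsulfinyl)-2,3-dihydro-4H-pyran-4-one (both sulfur epimers expected)
Conditions: mCPBA (1.0 equiv), CH2Cl2, −78 to −30 °C
Reagents that add atoms: 3-chloroperoxybenzoic acid, O=C(OO)c1cccc(Cl)c1
Why: One equivalent of peracid in the cold oxidises the sulfide chemoselectively and stops at the sulfoxide, and the uncontrolled sulfur stereocentre does not matter because sulfur leaves in step 12.

Step 10
Reactants: 15 methyl acetoacetate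
Product: 16 methyl 3-(trimethylsilyloxy)but-2-enoate (E/Z mixture expected)
Conditions: TMSCl, Et3N, hexane, rt
Reagents that add atoms: chlorotrimethylsilane, C[Si](C)(C)Cl
Why: O-silylation of the enol of a β-keto ester is the standard first stage towards its bis-silyl dienol ether.

Step 11
Reactants: 16 methyl 3-(trimethylsilyloxy)but-2-enoate
Product: 17 1-methoxy-1,3-bis(trimethylsilyloxy)buta-1,3-diene (C1=C2 geometry not controlled)
Conditions: LiN(iPr)2, THF, −78 °C; TMSCl, −78 °C to rt
Reagents that add atoms: chlorotrimethylsilane, C[Si](C)(C)Cl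
Why: γ-Deprotonation and O-silylation of the dienolate is the standard preparation of this diene, and its C1=C2 geometry is lost when that carbon becomes aromatic C5.

Step 12
Reactants: 14 (2S)-2-Ar-5-(phenylsulfinyl)-2,3-dihydro-4H-pyran-4-one; 17 1-methoxy-1,3-bis(trimethylsilyloxy)buta-1,3-diene
Product: 20 (2S)-2-Ar-5,7-dihydroxychroman-4-one, via cis-fused cycloadduct 18 (not isolated), via bis-silyl ether 19 (not isolated)
Conditions: 17 (3 equiv), toluene, rt to 90 °C; then 1 M HCl, THF, 0 °C
Reagents that add atoms: none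
Why: Proposed new method: the sulfinyl group and the C4 carbonyl on C4a lower the LUMO of C4a=C8a and put its largest coefficient on C8a, so the CH2 terminus of the electron-rich diene should bond to C8a and the ketene acetal carbon to C4a in a normal-demand Diels-Alder reaction (or its stepwise Michael/acylation equivalent); suprafacial addition leaves H-8a cis to the sulfinyl group, which permits thermal syn-elimination of benzenesulfenic acid (scavenged by excess diene), and 1,4-loss of methanol then aromatises ring A with oxygen at C5 and C7; the closest known reaction type is the tandem Diels-Alder/sulfoxide elimination of 2-sulfinylquinones, 2-sulfinylcycloalkenones and 3-sulfinylchromones with oxygenated silyloxydienes, not yet shown on a monocyclic 5-sulfinyl-2,3-dihydropyran-4-one; the transient centres C4a, C5 and C8a vanish, and C2 is untouched because no base is present.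

Step 13
Reactants: 20 (2S)-2-Ar-5,7-dihydroxychroman-4-one
Product: 21 (2S)-5,7-dihydroxy-2-{4-hydroxy-3-[5,7-dihydroxy-2-(4-hydroxyphenyl)-4-oxo-4H-chromen-6-yl]phenyl}chroman-4-one
Conditions: H2 (1 atm), Pd/C, EtOAc/THF, AcOH (trace), rt
Reagents that add atoms: none
Why: Hydrogenolysis of the four aryl benzyl ethers is much faster than reduction of the flavone C2''=C3'' bond or cleavage of the C2–O1 bond, and the slightly acidic aprotic medium keeps C3 from enolising, so C2 stays (S).

Compound list
1 | apigenin | O=c1cc(-c2ccc(O)cc2)oc2cc(O)cc(O)c12 | starting material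
2 | 7-(benzyloxy)-2-[4-(benzyloxy)phenyl]-5-hydroxy-4H-chromen-4-one | O=c1cc(-c2ccc(OCc3ccccc3)cc2)oc2cc(OCc3ccccc3)cc(O)c12 | intermediate
3 | 7-(benzyloxy)-2-[4-(benzyloxy)phenyl]-5-hydroxy-6-iodo-4H-chromen-4-one | O=c1cc(-c2ccc(OCc3ccccc3)cc2)oc2cc(OCc3ccccc3)c(I)c(O)c12 | intermediate
4 | 5,7-bis(benzyloxy)-2-[4-(benzyloxy)phenyl]-6-iodo-4H-chromen-4-one | O=c1cc(-c2ccc(OCc3ccccc3)cc2)oc2cc(OCc3ccccc3)c(I)c(OCc3ccccc3)c12 | intermediate
5 | 3-bromo-4-hydroxybenzaldehyde | O=Cc1ccc(O)c(Br)c1 | starting material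
6 | 4-(benzyloxy)-3-bromobenzaldehyde | O=Cc1ccc(OCc2ccccc2)c(Br)c1 | intermediate
7 | 4-(benzyloxy)-3-(4,4,5,5-tetramethyl-1,3,2-dioxaborolan-2-yl)benzaldehyde | O=Cc1ccc(OCc2ccccc2)c(B2OC(C)(C)C(C)(C)O2)c1 | intermediate
8 | 4-(benzyloxy)-3-{5,7-bis(benzyloxy)-2-[4-(benzyloxy)phenyl]-4-oxo-4H-chromen-6-yl}benzaldehyde | O=Cc1ccc(OCc2ccccc2)c(-c2c(OCc3ccccc3)cc3oc(-c4ccc(OCc5ccccc5)cc4)cc(=O)c3c2OCc2ccccc2)c1 | intermediate
9 | (E)-1-methoxy-3-(trimethylsilyloxy)buta-1,3-diene | CO/C=C/C(=C)O[Si](C)(C)C | starting material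
10 | (1E,5S)-5-Ar-1-methoxy-5-(trimethylsilyloxy)pent-1-en-3-one | CO/C=C/C(=O)C[C@@H](c2ccc(OCc3ccccc3)c(-c3c(OCc4ccccc4)cc4oc(-c5ccc(OCc6ccccc6)cc5)cc(=O)c4c3OCc3ccccc3)c2)O[Si](C)(C)C | intermediate
11 | (2S)-2-Ar-2,3-dihydro-4H-pyran-4-one | O=C1C[C@@H](c2ccc(OCc3ccccc3)c(-c3c(OCc4ccccc4)cc4oc(-c5ccc(OCc6ccccc6)cc5)cc(=O)c4c3OCc3ccccc3)c2)OC=C1 | intermediate
12 | (2S)-2-Ar-6-chloro-5-(phenylsulfanyl)tetrahydro-4H-pyran-4-one, C5/C6 diastereomers | O=C1C[C@@H](c2ccc(OCc3ccccc3)c(-c3c(OCc4ccccc4)cc4oc(-c5ccc(OCc6ccccc6)cc5)cc(=O)c4c3OCc3ccccc3)c2)OC(Cl)C1Sc1ccccc1 | intermediate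
13 | (2S)-2-Ar-5-(phenylsulfanyl)-2,3-dihydro-4H-pyran-4-one | O=C1C[C@@H](c2ccc(OCc3ccccc3)c(-c3c(OCc4ccccc4)cc4oc(-c5ccc(OCc6ccccc6)cc5)cc(=O)c4c3OCc3ccccc3)c2)OC=C1Sc1ccccc1 | intermediate
14 | (2S)-2-Ar-5-(phenylsulfinyl)-2,3-dihydro-4H-pyran-4-one, both sulfur epimers | O=C1C[C@@H](c2ccc(OCc3ccccc3)c(-c3c(OCc4ccccc4)cc4oc(-c5ccc(OCc6ccccc6)cc5)cc(=O)c4c3OCc3ccccc3)c2)OC=C1S(=O)c1ccccc1 | intermediate
15 | methyl acetoacetate | CC(=O)CC(=O)OC | starting material
16 | methyl 3-(trimethylsilyloxy)but-2-enoate, E/Z mixture | COC(=O)C=C(C)O[Si](C)(C)C | intermediate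
17 | 1-methoxy-1,3-bis(trimethylsilyloxy)buta-1,3-diene | COC(O[Si](C)(C)C)=CC(=C)O[Si](C)(C)C | intermediate
18 | (2S)-2-Ar-5-methoxy-4a-(phenylsulfinyl)-5,7-bis(trimethylsilyloxy)-2,3,4a,5,8,8a-hexahydro-4H-chromen-4-one, H-8a cis to sulfinyl, otherwise a diastereomer mixture | O=C1C[C@@H](c2ccc(OCc3ccccc3)c(-c3c(OCc4ccccc4)cc4oc(-c5ccc(OCc6ccccc6)cc5)cc(=O)c4c3OCc3ccccc3)c2)OC2CC(O[Si](C)(C)C)=CC(OC)(O[Si](C)(C)C)C12S(=O)c1ccccc1 | intermediate
19 | (2S)-2-Ar-5,7-bis(trimethylsilyloxy)chroman-4-one | O=C1C[C@@H](c2ccc(OCc3ccccc3)c(-c3c(OCc4ccccc4)cc4oc(-c5ccc(OCc6ccccc6)cc5)cc(=O)c4c3OCc3ccccc3)c2)Oc2cc(O[Si](C)(C)C)cc(O[Si](C)(C)C)c21 | intermediate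
20 | (2S)-2-Ar-5,7-dihydroxychroman-4-one | O=C1C[C@@H](c2ccc(OCc3ccccc3)c(-c3c(OCc4ccccc4)cc4oc(-c5ccc(OCc6ccccc6)cc5)cc(=O)c4c3OCc3ccccc3)c2)Oc2cc(O)cc(O)c21 | intermediate
21 | (2S)-5,7-dihydroxy-2-{4-hydroxy-3-[5,7-dihydroxy-2-(4-hydroxyphenyl)-4-oxo-4H-chromen-6-yl]phenyl}chroman-4-one | O=C1C[C@@H](c2ccc(O)c(-c3c(O)cc4oc(-c5ccc(O)cc5)cc(=O)c4c3O)c2)Oc2cc(O)cc(O)c21 | target

Total step count: 13. Longest linear sequence: 9 steps (steps 1, 2, 3, 6, 7, 8, 9, 12, 13).

Steps most likely to fail

Step 12. The push-pull C4a=C8a bond may be too poor a dienophile. A stepwise Michael-type adduct may open ring C by expelling O1 from C8a. The silyl ketene acetal may also consume the sulfoxide in a silicon-induced Pummerer process. The fallback sets out from 8 and returns at 21; it brings ring A in ready-made and closes ring C at O1–C2. Commercial 1-[2,4-bis(benzyloxy)-6-hydroxyphenyl]ethanone is silylated on both oxygens (TMSOTf, Et3N, CH2Cl2, 0 °C) to 1-[2,4-bis(benzyloxy)-6-(trimethylsilyloxy)phenyl]-1-(trimethylsilyloxy)ethene F1. A Mukaiyama aldol addition of this enol silane to 8 under Ti(OiPr)4 and (R)-BINOL, the antipode that opens the Re face, followed by mild acidic work-up, should give (3R)-3-Ar-1-[2,4-bis(benzyloxy)-6-hydroxyphenyl]-3-hydroxypropan-1-one F2. A Mitsunobu etherification (PPh3, DIAD, THF, 0 °C) lets the phenol displace the activated carbinol oxygen with inversion and should give (2S)-2-Ar-5,7-bis(benzyloxy)chroman-4-one F3. Hydrogenolysis under the conditions of step 13 removes all six benzyl groups and reaches 21.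

Step 8. Site selectivity may be lost through sulfenylation at the electron-rich C8'' or at C3'' of the flavone. The fallback sets out from 11 and returns at 13; it functionalises C4a by a nucleophile-triggered path that aromatic rings cannot follow. Iodine and pyridine in CH2Cl2 act by conjugate addition of pyridine at C8a, iodination of the enolate at C4a and loss of pyridine, and should give (2S)-2-Ar-5-iodo-2,3-dihydro-4H-pyran-4-one F4. Palladium-catalysed C–S coupling with thiophenol (Pd2(dba)3, Xantphos, iPr2NEt, 1,4-dioxane, 60 °C) then leads to 13.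

Step 7. The pyrone carbonyl may hold the titanium catalyst, so that slow turnover lets an unselective background addition erode facial selectivity. Long acid contact could also ionise the 4-alkoxybenzylic C2–O1 bond. The fallback sets out from 8 and returns at 11; it replaces Lewis acid activation by hydrogen-bond catalysis and uses a more reactive diene. Commercial (E)-3-(tert-butyldimethylsilyloxy)-N,N-dimethylbuta-1,3-dien-1-amine is combined with 8 and a catalytic amount of the tetra(1-naphthyl)-TADDOL enantiomer that selects the Si face (toluene, −60 °C). This should give (2S)-2-Ar-4-(tert-butyldimethylsilyloxy)-6-(dimethylamino)-3,6-dihydro-2H-pyran F5 as C6 epimers. Acetyl chloride (CH2Cl2, −78 °C) then removes the amino and silyl groups without protic acid to give 11.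

Further compounds
F1 | step 12 | 1-[2,4-bis(benzyloxy)-6-(trimethylsilyloxy)phenyl]-1-(trimethylsilyloxy)ethene | C=C(O[Si](C)(C)C)c1c(OCc2ccccc2)cc(OCc2ccccc2)cc1O[Si](C)(C)C
F2 | step 12 | (3R)-3-Ar-1-[2,4-bis(benzyloxy)-6-hydroxyphenyl]-3-hydroxypropan-1-one | O=C(C[C@H](c2ccc(OCc3ccccc3)c(-c3c(OCc4ccccc4)cc4oc(-c5ccc(OCc6ccccc6)cc5)cc(=O)c4c3OCc3ccccc3)c2)O)c1c(O)cc(OCc2ccccc2)cc1OCc1ccccc1
F3 | step 12 | (2S)-2-Ar-5,7-bis(benzyloxy)chroman-4-one | O=C1C[C@@H](c2ccc(OCc3ccccc3)c(-c3c(OCc4ccccc4)cc4oc(-c5ccc(OCc6ccccc6)cc5)cc(=O)c4c3OCc3ccccc3)c2)Oc2cc(OCc3ccccc3)cc(OCc3ccccc3)c21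
F4 | step 8 | (2S)-2-Ar-5-iodo-2,3-dihydro-4H-pyran-4-one | O=C1C[C@@H](c2ccc(OCc3ccccc3)c(-c3c(OCc4ccccc4)cc4oc(-c5ccc(OCc6ccccc6)cc5)cc(=O)c4c3OCc3ccccc3)c2)OC=C1I
F5 | step 7 | (2S)-2-Ar-4-(tert-butyldimethylsilyloxy)-6-(dimethylamino)-3,6-dihydro-2H-pyran, C6 epimers | CN(C)C1C=C(O[Si](C)(C)C(C)(C)C)C[C@@H](c2ccc(OCc3ccccc3)c(-c3c(OCc4ccccc4)cc4oc(-c5ccc(OCc6ccccc6)cc5)cc(=O)c4c3OCc3ccccc3)c2)O1
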